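The readings stem from a simulated flask on assumed constants; noise was put on by code.

Take two rate constants, k_L for the left-handed substrate and k_R for the right-handed one: what I want from the north run is their ratio s = k_L/k_R.

| setting | north | flask |
|---|---|---|
| left-handed substrate | 5 mM | 5.0 mM |
| right-handed substrate | 5 mM | 5.0 mM |
| partner | 7.5 mM | 7.50 mM |
| free catalyst | 22 µM | 22 µM |
| impurity | 12 µM | 12 µM |
| remark | the very flask that is asked about, followed so far |  |
| time |  | 5.0 min |

north run (percent of the left-handed substrate and right-handed substrate together charged)

| time / s | right-handed product / % | left-handed product / % | left-handed substrate / % |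
|---|---|---|---|
| 10.0 | 3.8 | 12.0 | 38.8 |
| 25.0 | 6.9 | 18.9 | 31.5 |
| 40.0 | 11.0 | 24.2 | 24.4 |
| 60.0 | 12.7 | 28.5 | 21.7 |
| 90.0 | 15.8 | 32.7 | 17.7 |

(standard deviation of a reading: 1 percentage point)

- free catalyst is single-handed; left-handed substrate and right-handed substrate are mirror images of each other, charged as a racemate, each of them at the stated concentration
- the analysis behind the earlier runs scatters by 1 percentage point, standard deviation

* amount of right-handed product in percent of the left-handed substrate and right-handed substrate together charged, at 15 s, 80 s and 5.0 min

**Question: what can you read without a clock?**
Suppose both substrates pass through the same round, with the same free catalyst and the same partner. Their rates then differ by k_L·L against k_R·D, where L and D are the left- and right-handed substrate. Dividing one rate by the other removes time, catalyst and partner, which leaves d ln L / d ln D = s.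

**Question: and D, which wasn't measured?**
Each substrate starts at 50.0%, so I take D as that start minus the right-handed product. The left-handed side supports this, since L plus left-handed product stands at 50.4% at 90.0 s. That reading gives s = 2.73, and this selectivity factor, the ratio of the two constants taken from the two remainders, is what I carry forward.

**Follow-up: one reading, with scatter?**
True, so I check it against others. The reading at 40.0 s gives 2.89, and the one at 60.0 s gives 2.85.

**Question: your numbers?**
Interpolating between neighbouring readings gives 4.83% at 15 s and 14.8% at 80 s. For the end, s says nothing about where the flask stops, so I turn to the partner, the limiting reagent, whose 7.50 mM is less than the substrates together. Taken one to one, it allows 75.0% conversion. At 90.0 s the right-handed product makes up 32.6% of the products, so, if that share holds and the whole partner charge is used one to one, my rough figure for 5.0 min is 24.4%.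

The forecast gives 5%, 14.9% and 22.5%, holding that “The left-handed substrate reacts about three times faster than the right-handed one”, and its last figure is lower than my 24.4%.

The flask gives 5.62%, 14.5% and 18.6%.

    partner + free catalyst + left-handed substrate → free catalyst + left-handed product (k = 3.40 × 10⁵ L² mol⁻² s⁻¹)
    partner + free catalyst + right-handed substrate → free catalyst + right-handed product (k = 1.20 × 10⁵ L² mol⁻² s⁻¹)
    free catalyst + impurity → spent catalyst (k = 71000 L mol⁻¹ s⁻¹)
    partner → decomposed reagent (k = 0.00500 s⁻¹)

At 5.00 min the flask holds 1.90 mM of decomposed reagent, and 0.969% of the partner charge is left. The left-handed substrate stands there at 13.4%. Putting this into the rule with s = 2.73, the right-handed substrate is its start times the remaining fraction of the left-handed substrate raised to the power 1/s, and the right-handed product is the start minus that, which comes to 19.1%.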